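## Retrosynthetic overview

Chain numbering used throughout: C1–C5 pentyl, C6–C9 ring carbons (ring oxygen between C6 and C9), C10 side-chain carbinol, C18=C19 alkene.

1. Target ⇒ C10-O-TBS tetrahydrofuranol; C7–O lauroylation and desilylation are the last two steps.
2. The only ring (tetrahydrofuran) ⇒ 6-chloro-syn-7,9-diol; 5-exo-tet SN2 by C9–OH with inversion at C6, after all four stereocentres are set.
3. Chlorodiol ⇒ β-ketochlorohydrin (1,3-syn reduction) ⇒ key C7–C8 bond by intermolecular lithium aldol of a C8–C19 methyl ketone with (R)-2-chloroheptanal (C1–C7).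
4. Methyl ketone ⇒ undec-10-enoyl chloride via auxiliary-controlled α-hydroxylation (C10), Weinreb amide and MeMgBr (C8); chloroaldehyde ⇒ heptanal by organocatalytic α-chlorination.

Assumption: the (5S)-imidazolidinone catalyst gives (S)-2-chloroalkanals, so the (5R)-catalyst is used for (R)-2-chloroheptanal; its ee is checked on a NaBH4-reduced aliquot before use. "rt" means 20–25 °C.

## Route

Step 1
Reactants: 1 undec-10-enoyl chloride; 2 (R)-4-benzyloxazolidin-2-one
Product: 4 (R)-4-benzyl-3-(undec-10-enoyl)oxazolidin-2-one, via lithium oxazolidinide 3 (not isolated)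
Conditions: n-BuLi, THF, −78 °C; then 1, −78 → 0 °C
Reagents that add atoms: none
Why: N-acylation of the lithiated oxazolidinone by the acid chloride gives the imide cleanly; no new stereocentre is formed and the auxiliary centre is untouched.

Step 2
Reactants: 4 (R)-4-benzyl-3-(undec-10-enoyl)oxazolidin-2-one
Product: 6 (R)-4-benzyl-3-[(R)-2-hydroxyundec-10-enoyl]oxazolidin-2-one, via sodium Z-enolate 5 (not isolated)
Conditions: NaN(SiMe3)2, THF, −78 °C; 3-phenyl-2-(phenylsulfonyl)oxaziridine, −78 °C; AcOH quench at −78 °C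
Reagents that add atoms: 3-phenyl-2-(phenylsulfonyl)oxaziridine, O=S(=O)(c1ccccc1)N1OC1c1ccccc1
Why: Evans–Davis enolate hydroxylation: the chelated sodium Z-enolate is oxidised on the face opposite the benzyl group, setting C10 as (R) (typically ≥95:5, minor isomer removed by chromatography), and the isolated alkene is inert at −78 °C.

Step 3
Reactants: 6 (R)-4-benzyl-3-[(R)-2-hydroxyundec-10-enoyl]oxazolidin-2-one
Product: 7 (R)-2-hydroxy-N-methoxy-N-methylundec-10-enamide
Conditions: MeNHOMe·HCl, AlMe3, CH2Cl2, 0 °C → rt; aq. KNaC4H4O6 work-up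
Reagents that add atoms: N,O-dimethylhydroxylamine hydrochloride, CNOC.Cl
Why: Weinreb transamination: the aluminium alkoxide of the α-hydroxyl chelates and activates the exocyclic carbonyl, so the aluminium amide transfers only the acyl group and releases the auxiliary without touching C10.

Step 4
Reactants: 7 (R)-2-hydroxy-N-methoxy-N-methylundec-10-enamide
Product: 8 (R)-2-(tert-butyldimethylsilyloxy)-N-methoxy-N-methylundec-10-enamide
Conditions: TBSCl, imidazole, DMF, rt
Reagents that add atoms: tert-butyldimethylsilyl chloride, CC(C)(C)[Si](C)(C)Cl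
Why: Imidazole-mediated silylation of the secondary alcohol (silyl ether protection) is mild and non-basic enough to leave the α-centre intact.

Step 5
Reactants: 8 (R)-2-(tert-butyldimethylsilyloxy)-N-methoxy-N-methylundec-10-enamide
Product: 10 (R)-3-(tert-butyldimethylsilyloxy)dodec-11-en-2-one, via magnesium hemiaminal adduct 9 (not isolated)
Conditions: MeMgBr, THF, 0 °C; aq. NH4Cl
Reagents that add atoms: methylmagnesium bromide, C[Mg]Br
Why: Weinreb ketone synthesis: the chelated tetrahedral adduct blocks over-addition and collapses only on work-up, giving the methyl ketone (C8 introduced) without epimerising C10.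

Step 6
Reactants: 11 heptanal
Product: 12 (R)-2-chloroheptanal
Conditions: (5R)-5-benzyl-2,2,3-trimethylimidazolidin-4-one·CF3CO2H (5 mol %), 2,3,4,5,6,6-hexachlorocyclohexa-2,4-dien-1-one, acetone, −30 °C; cold pentane extraction, used at once
Reagents that add atoms: 2,3,4,5,6,6-hexachlorocyclohexa-2,4-dien-1-one, O=C1C(Cl)=C(Cl)C(Cl)=C(Cl)C1(Cl)Cl
Why: Enamine organocatalysis (asymmetric α-chlorination): the E-enamine is chlorinated on the face opposite the catalyst benzyl group, setting C6 as (R) in about 92% ee.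

Step 7
Reactants: 10 (R)-3-(tert-butyldimethylsilyloxy)dodec-11-en-2-one; 12 (R)-2-chloroheptanal
Product: 14 (6R,7S,10R)-10-(tert-butyldimethylsilyloxy)-6-chloro-7-hydroxynonadec-18-en-9-one, via lithium enolate 13 (not isolated)
Conditions: LiN(iPr)2 (commercial solution), THF, −78 °C, 40 min; then 12, −78 °C, 20 min; AcOH/THF quench at −78 °C
Reagents that add atoms: none
Why: Intermolecular lithium aldol addition of the kinetic methyl enolate forms the key C7–C8 bond; Cornforth (polar Felkin–Anh) addition to the α-chloroaldehyde gives the 1,2-anti chlorohydrin and sets C7 as (S), and adducts from residual (S)-12 are diastereomers removable by chromatography.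

Step 8
Reactants: 14 (6R,7S,10R)-10-(tert-butyldimethylsilyloxy)-6-chloro-7-hydroxynonadec-18-en-9-one
Product: 16 (6R,7S,9R,10R)-10-(tert-butyldimethylsilyloxy)-6-chlorononadec-18-ene-7,9-diol, via diethylboron chelate 15 (not isolated)
Conditions: Et2BOMe, THF/MeOH 4:1, −78 °C; NaBH4, −78 °C; AcOH; MeOH co-evaporation
Reagents that add atoms: none
Why: Narasaka–Prasad reduction: external hydride attacks the six-membered boron chelate axially to give the 1,3-syn diol, setting C9 as (R), and this is also the Felkin–Anh face relative to the C10 silyloxy group (matched).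

Step 9
Reactants: 16 (6R,7S,9R,10R)-10-(tert-butyldimethylsilyloxy)-6-chlorononadec-18-ene-7,9-diol
Product: 17 (2S,3S,5R)-5-[(1R)-1-(tert-butyldimethylsilyloxy)dec-9-en-1-yl]-2-pentyltetrahydrofuran-3-ol
Conditions: AgOTf, Ag2O, THF, rt → 45 °C, dark
Reagents that add atoms: none
Why: AgOTf-assisted intramolecular SN2 etherification (5-exo-tet): C9–OH displaces chloride with inversion at C6 (R → S), giving the 2,3-cis-2,5-trans tetrahydrofuran, while Ag2O scavenges the acid so the silyl ether survives and no base is present to form the epoxide.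

Step 10
Reactants: 17 (2S,3S,5R)-5-[(1R)-1-(tert-butyldimethylsilyloxy)dec-9-en-1-yl]-2-pentyltetrahydrofuran-3-ol; 18 dodecanoyl chloride
Product: 19 (2S,3S,5R)-5-[(1R)-1-(tert-butyldimethylsilyloxy)dec-9-en-1-yl]-2-pentyltetrahydrofuran-3-yl dodecanoate
Conditions: pyridine, DMAP (cat.), CH2Cl2, 0 °C → rt
Reagents that add atoms: none
Why: DMAP-catalysed acylation (esterification) of the only free hydroxyl, C7–OH, places the laurate regiospecifically with retention at C7.

Step 11
Reactants: 19 (2S,3S,5R)-5-[(1R)-1-(tert-butyldimethylsilyloxy)dec-9-en-1-yl]-2-pentyltetrahydrofuran-3-yl dodecanoate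
Product: 20 (2S,3S,5R)-5-[(1R)-1-hydroxydec-9-en-1-yl]-2-pentyltetrahydrofuran-3-yl dodecanoate
Conditions: HF·pyridine, pyridine, THF, 0 °C → rt
Reagents that add atoms: none
Why: Fluoride-mediated desilylation under buffered conditions frees C10–OH without touching the ester or alkene, and the trans 1,4-related oxygens make acyl migration unfavourable.

## Compound list

1 | undec-10-enoyl chloride | C=CCCCCCCCCC(=O)Cl | starting material
2 | (R)-4-benzyloxazolidin-2-one | O=C1N[C@H](Cc2ccccc2)CO1 | starting material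
3 | lithium (R)-4-benzyl-2-oxooxazolidin-3-ide | [Li]N1[C@H](Cc2ccccc2)COC1=O | intermediate
4 | (R)-4-benzyl-3-(undec-10-enoyl)oxazolidin-2-one | C=CCCCCCCCCC(=O)N1[C@H](Cc2ccccc2)COC1=O | intermediate
5 | sodium (Z)-1-[(R)-4-benzyl-2-oxooxazolidin-3-yl]undeca-1,10-dien-1-olate | C=CCCCCCCC/C=C(\O[Na])N1[C@H](Cc2ccccc2)COC1=O | intermediate
6 | (R)-4-benzyl-3-[(R)-2-hydroxyundec-10-enoyl]oxazolidin-2-one | C=CCCCCCCC[C@@H](O)C(=O)N1[C@H](Cc2ccccc2)COC1=O | intermediate
7 | (R)-2-hydroxy-N-methoxy-N-methylundec-10-enamide | C=CCCCCCCC[C@@H](O)C(=O)N(C)OC | intermediate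
8 | (R)-2-(tert-butyldimethylsilyloxy)-N-methoxy-N-methylundec-10-enamide | C=CCCCCCCC[C@@H](O[Si](C)(C)C(C)(C)C)C(=O)N(C)OC | intermediate
9 | bromomagnesium (3R)-3-(tert-butyldimethylsilyloxy)-2-[methoxy(methyl)amino]dodec-11-en-2-olate (C2 epimers) | C=CCCCCCCC[C@@H](O[Si](C)(C)C(C)(C)C)C(C)(O[Mg]Br)N(C)OC | intermediate
10 | (R)-3-(tert-butyldimethylsilyloxy)dodec-11-en-2-one | C=CCCCCCCC[C@@H](O[Si](C)(C)C(C)(C)C)C(C)=O | intermediate
11 | heptanal | CCCCCCC=O | starting material
12 | (R)-2-chloroheptanal | CCCCC[C@@H](Cl)C=O | intermediate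
13 | lithium (R)-3-(tert-butyldimethylsilyloxy)dodeca-1,11-dien-2-olate | C=CCCCCCCC[C@@H](O[Si](C)(C)C(C)(C)C)C(=C)O[Li] | intermediate
14 | (6R,7S,10R)-10-(tert-butyldimethylsilyloxy)-6-chloro-7-hydroxynonadec-18-en-9-one | CCCCC[C@@H](Cl)[C@@H](O)CC(=O)[C@H](O[Si](C)(C)C(C)(C)C)CCCCCCCC=C | intermediate
15 | (6R,7S,10R)-10-(tert-butyldimethylsilyloxy)-6-chloro-7-[(diethylboranyl)oxy]nonadec-18-en-9-one | CCCCC[C@@H](Cl)[C@@H](OB(CC)CC)CC(=O)[C@H](O[Si](C)(C)C(C)(C)C)CCCCCCCC=C | intermediate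
16 | (6R,7S,9R,10R)-10-(tert-butyldimethylsilyloxy)-6-chlorononadec-18-ene-7,9-diol | CCCCC[C@@H](Cl)[C@@H](O)C[C@@H](O)[C@H](O[Si](C)(C)C(C)(C)C)CCCCCCCC=C | intermediate
17 | (2S,3S,5R)-5-[(1R)-1-(tert-butyldimethylsilyloxy)dec-9-en-1-yl]-2-pentyltetrahydrofuran-3-ol | C=CCCCCCCC[C@@H](O[Si](C)(C)C(C)(C)C)[C@H]1C[C@H](O)[C@H](CCCCC)O1 | intermediate
18 | dodecanoyl chloride | CCCCCCCCCCCC(=O)Cl | starting material
19 | (2S,3S,5R)-5-[(1R)-1-(tert-butyldimethylsilyloxy)dec-9-en-1-yl]-2-pentyltetrahydrofuran-3-yl dodecanoate | C=CCCCCCCC[C@@H](O[Si](C)(C)C(C)(C)C)[C@H]1C[C@H](OC(=O)CCCCCCCCCCC)[C@H](CCCCC)O1 | intermediate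
20 | (2S,3S,5R)-5-[(1R)-1-hydroxydec-9-en-1-yl]-2-pentyltetrahydrofuran-3-yl dodecanoate | C=CCCCCCCC[C@@H](O)[C@H]1C[C@H](OC(=O)CCCCCCCCCCC)[C@H](CCCCC)O1 | target

## Step count and risks

Total step count: 11. Longest linear sequence: 10 steps (steps 1–5 and 7–11, from 1 to 20); step 6 is a one-step side branch.

The three steps most likely to fail:

**Step 7 (aldol).** Risks are modest anti selectivity with this chiral enolate and base-induced loss of the chloroaldehyde. The fallback sets out from 10 and comes back at 14. It replaces the closed lithium transition state by an open Lewis-acid Mukaiyama aldol. Enolate 13 is trapped with Me3SiCl (LiN(iPr)2, THF, −78 °C) to give the silyl enol ether (R)-3-(tert-butyldimethylsilyloxy)-2-(trimethylsilyloxy)dodeca-1,11-diene F1. F1 is added to 12 with BF3·OEt2 in CH2Cl2 at −78 °C. The open transition state keeps the Cornforth preference for the 1,2-anti chlorohydrin under non-basic conditions, and aqueous work-up returns 14.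

**Step 8 (1,3-syn reduction).** The risk is low selectivity if the boron chelate and the α-silyloxy centre do not cooperate as expected. The fallback sets out from 14 and comes back at 16. It changes from 1,3-chelation control to 1,2-Felkin–Anh control on a capped substrate. Et3SiOTf and 2,6-lutidine (CH2Cl2, −78 °C) give the triethylsilyl ether (6R,7S,10R)-10-(tert-butyldimethylsilyloxy)-6-chloro-7-(triethylsilyloxy)nonadec-18-en-9-one F2. Reduction with LiBH(s-Bu)3 in THF at −78 °C, directed by the C10 silyloxy group, gives the 9,10-syn alcohol (6R,7S,9R,10R)-10-(tert-butyldimethylsilyloxy)-6-chloro-7-(triethylsilyloxy)nonadec-18-en-9-ol F3. Pyridinium p-toluenesulfonate in MeOH at 0 °C removes only the triethylsilyl group and gives 16.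

**Step 9 (ring closure).** Risks are slow closure because the nucleophilic C9–OH sits next to the bulky silyl ether, and 1,2-silyl migration onto C9–O. The fallback sets out from 7 and comes back at 20. It changes the C10 protecting group to one that cannot migrate and is much smaller.
- 4-Methoxybenzyl 2,2,2-trichloroacetimidate with catalytic camphorsulfonic acid (CH2Cl2, rt) gives (R)-N-methoxy-2-[(4-methoxybenzyl)oxy]-N-methylundec-10-enamide F4.
- MeMgBr, through the bromomagnesium hemiaminal adduct F5, gives (R)-3-[(4-methoxybenzyl)oxy]dodec-11-en-2-one F6.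
- LiN(iPr)2 gives the lithium enolate F7, which adds to 12 to give (6R,7S,10R)-6-chloro-7-hydroxy-10-[(4-methoxybenzyl)oxy]nonadec-18-en-9-one F8.
- Et2BOMe/NaBH4, through the diethylboron chelate F9, gives (6R,7S,9R,10R)-6-chloro-10-[(4-methoxybenzyl)oxy]nonadec-18-ene-7,9-diol F10.
- AgOTf/Ag2O in THF closes the ring to (2S,3S,5R)-5-[(1R)-1-[(4-methoxybenzyl)oxy]dec-9-en-1-yl]-2-pentyltetrahydrofuran-3-ol F11.
- Acylation with 18 (pyridine, DMAP) gives (2S,3S,5R)-5-[(1R)-1-[(4-methoxybenzyl)oxy]dec-9-en-1-yl]-2-pentyltetrahydrofuran-3-yl dodecanoate F12.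
- 2,3-Dichloro-5,6-dicyano-1,4-benzoquinone in CH2Cl2/pH 7 buffer removes the ether and gives 20.

## Further compounds

F1 | step 7 | (R)-3-(tert-butyldimethylsilyloxy)-2-(trimethylsilyloxy)dodeca-1,11-diene | C=CCCCCCCC[C@@H](O[Si](C)(C)C(C)(C)C)C(=C)O[Si](C)(C)C
F2 | step 8 | (6R,7S,10R)-10-(tert-butyldimethylsilyloxy)-6-chloro-7-(triethylsilyloxy)nonadec-18-en-9-one | CCCCC[C@@H](Cl)[C@@H](O[Si](CC)(CC)CC)CC(=O)[C@H](O[Si](C)(C)C(C)(C)C)CCCCCCCC=C
F3 | step 8 | (6R,7S,9R,10R)-10-(tert-butyldimethylsilyloxy)-6-chloro-7-(triethylsilyloxy)nonadec-18-en-9-ol | CCCCC[C@@H](Cl)[C@@H](O[Si](CC)(CC)CC)C[C@@H](O)[C@H](O[Si](C)(C)C(C)(C)C)CCCCCCCC=C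
F4 | step 9 | (R)-N-methoxy-2-[(4-methoxybenzyl)oxy]-N-methylundec-10-enamide | C=CCCCCCCC[C@@H](OCc1ccc(OC)cc1)C(=O)N(C)OC
F5 | step 9 | bromomagnesium (3R)-2-[methoxy(methyl)amino]-3-[(4-methoxybenzyl)oxy]dodec-11-en-2-olate (C2 epimers) | C=CCCCCCCC[C@@H](OCc1ccc(OC)cc1)C(C)(O[Mg]Br)N(C)OC
F6 | step 9 | (R)-3-[(4-methoxybenzyl)oxy]dodec-11-en-2-one | C=CCCCCCCC[C@@H](OCc1ccc(OC)cc1)C(C)=O
F7 | step 9 | lithium (R)-3-[(4-methoxybenzyl)oxy]dodeca-1,11-dien-2-olate | C=CCCCCCCC[C@@H](OCc1ccc(OC)cc1)C(=C)O[Li]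
F8 | step 9 | (6R,7S,10R)-6-chloro-7-hydroxy-10-[(4-methoxybenzyl)oxy]nonadec-18-en-9-one | CCCCC[C@@H](Cl)[C@@H](O)CC(=O)[C@H](OCc1ccc(OC)cc1)CCCCCCCC=C
F9 | step 9 | (6R,7S,10R)-6-chloro-7-[(diethylboranyl)oxy]-10-[(4-methoxybenzyl)oxy]nonadec-18-en-9-one | CCCCC[C@@H](Cl)[C@@H](OB(CC)CC)CC(=O)[C@H](OCc1ccc(OC)cc1)CCCCCCCC=C
F10 | step 9 | (6R,7S,9R,10R)-6-chloro-10-[(4-methoxybenzyl)oxy]nonadec-18-ene-7,9-diol | CCCCC[C@@H](Cl)[C@@H](O)C[C@@H](O)[C@H](OCc1ccc(OC)cc1)CCCCCCCC=C
F11 | step 9 | (2S,3S,5R)-5-[(1R)-1-[(4-methoxybenzyl)oxy]dec-9-en-1-yl]-2-pentyltetrahydrofuran-3-ol | C=CCCCCCCC[C@@H](OCc1ccc(OC)cc1)[C@H]1C[C@H](O)[C@H](CCCCC)O1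
F12 | step 9 | (2S,3S,5R)-5-[(1R)-1-[(4-methoxybenzyl)oxy]dec-9-en-1-yl]-2-pentyltetrahydrofuran-3-yl dodecanoate | C=CCCCCCCC[C@@H](OCc1ccc(OC)cc1)[C@H]1C[C@H](OC(=O)CCCCCCCCCCC)[C@H](CCCCC)O1
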